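**Plan**

- Cuts, in retrosynthetic order: the C17=C18 alkene beside the butenolide (olefination), the C5–O1 bond of ring A, the C4–C5 bond (allyl–alkenyl coupling), the C3–C8 bond (Morita–Baylis–Hillman) and the C9–C10 bond (nitrile alkylation). The chain is numbered on from ring A: C8 is the alkylidene carbon and C18 the carbon attached to the butenolide.
- Enabling feature: in ring A (O1, carbonyl C2, C3, C4, C5) the single stereocentre C5 is allylic and bonded to O1, and its alkene C6=C7 ends in a carbon with two methyl groups. C5–C6–C7 is therefore an allyl unit with a symmetric C7 terminus, so an achiral C7 carbonate can be ionised and the two faces of the allyl can exchange.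
- Forward: geraniol is extended to a C12 aldehyde; methyl acrylate and then an alkenylboronate build the open-chain seco-acid; ring A closes by palladium-catalysed lactonisation; the butenolide ring is brought in preformed as a phosphonate and attached last.
- Stereochemistry: C5 (S) comes from the chiral diphosphine ligand in the ring closure. The C11=C12 and C15=C16 alkenes come from geraniol and its E-selective allylic oxidation, C3=C8 (E) from the allylic coupling, C17=C18 (E) from the final olefination.

Key step: step 12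

Abbreviations: TBS = tert-butyldimethylsilyl, Bpin = 4,4,5,5-tetramethyl-1,3,2-dioxaborolan-2-yl, Boc = tert-butoxycarbonyl.

Remark on the chemistry: the diamine ligand is used as whichever enantiomer gives S at C5; the two mirror images are equally available, and a first run would show the sense of induction.

**Route**

Step 1
Reactants: 1 geraniol
Product: 2 geranyl TBS ether
Conditions: TBSCl, imidazole, DMF, 0 °C to rt
Reagents that add atoms: tert-butyldimethylsilyl chloride, CC(C)(C)[Si](C)(C)Cl
Why: Routine silylation of a primary allylic alcohol; a silyl ether is chosen because an ester at this terminus would later be ionised by palladium.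

Step 2
Reactants: 2 geranyl TBS ether
Product: 3 (2E,6E)-8-(TBSO)-2,6-dimethylocta-2,6-dien-1-ol
Conditions: SeO2 (0.1 equiv), t-BuOOH (2 equiv), salicylic acid (0.1 equiv), CH2Cl2, 0 °C to rt
Reagents that add atoms: tert-butyl hydroperoxide, CC(C)(C)OO (terminal oxidant; the oxygen is passed on through catalytic selenium dioxide, O=[Se]=O)
Why: Riley-type allylic oxidation (ene reaction, then 2,3-sigmatropic shift) should take place at the E-methyl group of the more electron-rich terminal alkene and give the E allylic alcohol.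

Step 3
Reactants: 3 (2E,6E)-8-(TBSO)-2,6-dimethylocta-2,6-dien-1-ol
Product: 4 (2E,6E)-8-bromo-3,7-dimethylocta-2,6-dien-1-yl TBS ether
Conditions: CBr4, PPh3, CH2Cl2, 0 °C
Reagents that add atoms: carbon tetrabromide, BrC(Br)(Br)Br
Why: Appel bromination displaces the alkoxyphosphonium group by SN2 under neutral conditions, so the silyl ether and both alkene geometries should be untouched.

Step 4
Reactants: 4 (2E,6E)-8-bromo-3,7-dimethylocta-2,6-dien-1-yl TBS ether; 5 acetonitrile
Product: 7 (4E,8E)-10-(TBSO)-4,8-dimethyldeca-4,8-dienenitrile, via cyanomethyllithium 6 (not isolated)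
Conditions: MeCN (3 equiv), n-BuLi (2.8 equiv), THF, −78 °C; then 4, −78 to −40 °C
Reagents that add atoms: none
Why: SN2 alkylation of a nitrile-stabilised carbanion by a primary allylic bromide forms the C9–C10 bond; excess anion at low temperature should suppress double alkylation.

Step 5
Reactants: 7 (4E,8E)-10-(TBSO)-4,8-dimethyldeca-4,8-dienenitrile
Product: 9 (4E,8E)-10-(TBSO)-4,8-dimethyldeca-4,8-dienal, via N-aluminio aldimine 8 (not isolated)
Conditions: i-Bu2AlH (1.2 equiv), CH2Cl2, −78 °C; then aq. potassium sodium tartrate, rt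
Reagents that add atoms: water, O
Why: Partial reduction of a nitrile stops at the N-aluminated imine, which hydrolyses on work-up to the aldehyde without over-reduction.

Step 6
Reactants: 9 (4E,8E)-10-(TBSO)-4,8-dimethyldeca-4,8-dienal; 10 methyl acrylate
Product: 11 methyl (6E,10E)-12-(TBSO)-3-hydroxy-6,10-dimethyl-2-methylidenedodeca-6,10-dienoate (racemic)
Conditions: DABCO (1 equiv), methyl acrylate (3 equiv), 1,4-dioxane/H2O (1:1), rt
Reagents that add atoms: none
Why: Morita–Baylis–Hillman reaction of an unhindered aliphatic aldehyde forms the C3–C8 bond; the carbinol centre is formed racemic and is erased in step 9.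

Step 7
Reactants: 11 Morita–Baylis–Hillman alcohol
Product: 12 methyl (6E,10E)-3-acetoxy-12-(TBSO)-6,10-dimethyl-2-methylidenedodeca-6,10-dienoate (racemic)
Conditions: AcCl, pyridine, CH2Cl2, 0 °C
Reagents that add atoms: acetyl chloride, CC(Cl)=O
Why: Simple O-acylation turns the secondary allylic alcohol into a leaving group for palladium; pyridine without a stronger nucleophilic catalyst should avoid allylic transposition of the acetate.

Step 8
Reactants: 13 2-methylbut-3-yn-2-ol
Product: 14 (3E)-2-methyl-4-Bpin-but-3-en-2-ol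
Conditions: CuCl (5 mol%), Xantphos (5 mol%), NaOt-Bu (10 mol%), B2pin2 (1.1 equiv), MeOH (2 equiv), THF, rt
Reagents that add atoms: bis(pinacolato)diboron, CC1(C)OB(OC1(C)C)B1OC(C)(C)C(C)(C)O1
Why: Copper-catalysed formal hydroboration: a boryl complex of monovalent copper adds syn across the terminal alkyne with boron at the unhindered carbon, and methanol protonates the alkenylcopper, so the E alkenylboronate should result with the free tertiary alcohol tolerated.

Step 9
Reactants: 12 Morita–Baylis–Hillman acetate; 14 (3E)-2-methyl-4-Bpin-but-3-en-2-ol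
Product: 15 methyl (2E,6E,10E)-12-(TBSO)-2-[(2E)-4-hydroxy-4-methylpent-2-en-1-yl]-6,10-dimethyldodeca-2,6,10-trienoate
Conditions: Pd(PPh3)4 (5 mol%), K2CO3 (2 equiv), THF/H2O (10:1), 50 °C
Reagents that add atoms: none
Why: Tsuji–Trost ionisation of the acetate by zerovalent palladium gives a 2-(methoxycarbonyl)allyl complex that takes the alkenyl group from boron (Suzuki–Miyaura-type transmetallation) and couples at its unsubstituted CH2 terminus, so the C4–C5 bond forms with allylic transposition, the alkenyl geometry is retained and C3=C8 should be E because the chain lies away from the ester in both the allyl complex and the product.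

Step 10
Reactants: 15 hydroxy trienoate
Product: 17 methyl (2E,6E,10E)-2-[(2E)-4-(Boc-oxy)-4-methylpent-2-en-1-yl]-12-(TBSO)-6,10-dimethyldodeca-2,6,10-trienoate, via lithium alkoxide 16 (not isolated)
Conditions: LiN(SiMe3)2 (1.05 equiv), THF, −78 °C; Boc2O (1.3 equiv), −78 to 0 °C; H2O quench
Reagents that add atoms: di-tert-butyl dicarbonate, CC(C)(C)OC(=O)OC(=O)OC(C)(C)C
Why: O–H deprotonation is far faster than any C–H deprotonation of the enoate, and acylation of the tertiary alkoxide gives a tert-butyl carbonate, chosen over a methyl carbonate because a carbonate flanked by two tertiary alkoxy groups should survive the ester hydrolysis that follows.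

Step 11
Reactants: 17 Boc carbonate methyl ester
Product: 19 (2E,6E,10E)-2-[(2E)-4-(Boc-oxy)-4-methylpent-2-en-1-yl]-12-(TBSO)-6,10-dimethyldodeca-2,6,10-trienoic acid (achiral), via lithium carboxylate 18 (not isolated)
Conditions: LiOH·H2O (3 equiv), THF/H2O (3:1), 0 °C to rt; then cold 0.5 M HCl to pH 4; used without storage
Reagents that add atoms: lithium hydroxide, [Li+].[OH-]
Why: Saponification: hydroxide attacks the methyl ester carbonyl, while the hindered di-tert-alkyl carbonate and the silyl ether should be left alone; brief acidification to pH 4 in the cold frees the acid without ionising the tertiary allylic carbonate.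

Step 12
Reactants: 19 achiral seco-acid with the C7 tert-butyl carbonate
Product: 20 (3E,5S)-3-[(4E,8E)-10-(TBSO)-4,8-dimethyldeca-4,8-dien-1-ylidene]-5-(2-methylprop-1-en-1-yl)oxolan-2-one
Conditions: Pd2(dba)3·CHCl3 (2.5 mol%), N,N'-(trans-cyclohexane-1,2-diyl)bis[2-(diphenylphosphanyl)benzamide] (7.5 mol%, the antipode that gives 20), CH2Cl2 (0.05 M), 0 °C, stopped when 19 is consumed
Reagents that add atoms: none
Why: Zerovalent palladium carrying the chiral diphosphine ionises the tertiary carbonate with loss of CO2 and tert-butoxide (which deprotonates the acid), giving a cationic allyl complex of divalent palladium over C5–C6–C7. Because C7 bears two methyl groups, the two diastereomeric complexes exchange faces by an eta-3 to eta-1 to eta-3 shift at C7 faster than they are trapped, so the ligand pocket decides which one cyclises (dynamic asymmetric transformation). Ring A closes by 5-exo attack of the carboxylate oxygen O1 on C5, anti to palladium; attack at C7 would need a seven-membered ring holding an E alkene and is excluded. C5 is set by the ligand alone, since 19 has no stereocentre and the C3=C8 geometry is already fixed. The closest known reaction type is the Tsuji–Trost asymmetric allylic substitution with carboxylate and phenol nucleophiles, together with dynamic alkylations of allyl systems that have a doubly substituted terminus. The step needs face selection and substitution ahead of β-hydride loss from the C7 methyl groups; the short tether holds the carboxylate next to C5 for fast closure, and stopping at conversion should limit re-ionisation of the allylic lactone.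

Step 13
Reactants: 20 silyl-protected lactone
Product: 21 (3E,5S)-3-[(4E,8E)-10-hydroxy-4,8-dimethyldeca-4,8-dien-1-ylidene]-5-(2-methylprop-1-en-1-yl)oxolan-2-one
Conditions: HF·pyridine, pyridine, THF, 0 °C to rt
Reagents that add atoms: none
Why: Fluoride-driven cleavage of the primary silyl ether under buffered conditions should leave the allylic lactone C5–O1 bond and the alkylidene in place.

Step 14
Reactants: 21 allylic alcohol
Product: 22 (2E,6E,10E)-3,7-dimethyl-10-[(5S)-5-(2-methylprop-1-en-1-yl)-2-oxooxolan-3-ylidene]deca-2,6-dienal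
Conditions: MnO2 (activated, 15 equiv), CH2Cl2, rt
Reagents that add atoms: none
Why: MnO2 oxidises only the allylic alcohol, giving the E enal under neutral conditions without touching C5.

Step 15
Reactants: 23 1,3-dihydroxyacetone (supplied as its dimer); 24 ethyl (triphenylphosphoranylidene)acetate
Product: 26 4-(hydroxymethyl)furan-2(5H)-one, via dihydroxy ester 25 (not isolated)
Conditions: CH2Cl2, rt
Reagents that add atoms: none
Why: Wittig olefination of the ketone with a stabilised ylide gives an enoate in which one of the two equivalent hydroxymethyl groups is always cis to the ester and lactonises spontaneously.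

Step 16
Reactants: 26 4-(hydroxymethyl)furan-2(5H)-one
Product: 27 4-(bromomethyl)furan-2(5H)-one
Conditions: CBr4, PPh3, CH2Cl2, 0 °C
Reagents that add atoms: carbon tetrabromide, BrC(Br)(Br)Br
Why: Appel bromination of a primary allylic alcohol under neutral conditions spares the butenolide.

Step 17
Reactants: 27 4-(bromomethyl)furan-2(5H)-one
Product: 28 diethyl [(5-oxo-2,5-dihydrofuran-3-yl)methyl]phosphonate
Conditions: P(OEt)3 (2 equiv), toluene, 110 °C
Reagents that add atoms: triethyl phosphite, CCOP(OCC)OCC
Why: Michaelis–Arbuzov reaction of a reactive primary allylic bromide, with bromoethane distilling off.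

Step 18
Reactants: 22 enal; 28 butenolide phosphonate
Product: 30 (3E,5S)-3-[(4E,8E,10E)-4,8-dimethyl-11-(5-oxo-2,5-dihydrofuran-3-yl)undeca-4,8,10-trien-1-ylidene]-5-(2-methylprop-1-en-1-yl)oxolan-2-one, via lithiated phosphonate 29 (not isolated)
Conditions: 28 (1.3 equiv), LiN(SiMe3)2 (1.2 equiv), THF, −78 °C; then 22, −78 to 0 °C
Reagents that add atoms: none
Why: Vinylogous Horner–Wadsworth–Emmons olefination: the anion, delocalised into the butenolide, reacts at the phosphorus-bearing carbon with the enal and should give the E C17=C18 alkene, while keeping base below the amount of phosphonate keeps ring A away from free strong base.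

**Compound list**

1 | geraniol, (2E)-3,7-dimethylocta-2,6-dien-1-ol | CC(C)=CCC/C(C)=C/CO | starting material
2 | tert-butyl{[(2E)-3,7-dimethylocta-2,6-dien-1-yl]oxy}dimethylsilane | CC(C)=CCC/C(C)=C/CO[Si](C)(C)C(C)(C)C | intermediate
3 | (2E,6E)-8-{[tert-butyl(dimethyl)silyl]oxy}-2,6-dimethylocta-2,6-dien-1-ol | OC/C(C)=C/CC/C(C)=C/CO[Si](C)(C)C(C)(C)C | intermediate
4 | {[(2E,6E)-8-bromo-3,7-dimethylocta-2,6-dien-1-yl]oxy}(tert-butyl)dimethylsilane | BrC/C(C)=C/CC/C(C)=C/CO[Si](C)(C)C(C)(C)C | intermediate
5 | acetonitrile | CC#N | starting material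
6 | cyanomethyllithium | [Li+].[CH2-]C#N | intermediate
7 | (4E,8E)-10-{[tert-butyl(dimethyl)silyl]oxy}-4,8-dimethyldeca-4,8-dienenitrile | N#CCC/C(C)=C/CC/C(C)=C/CO[Si](C)(C)C(C)(C)C | intermediate
8 | (4E,8E)-10-{[tert-butyl(dimethyl)silyl]oxy}-N-(diisobutylalumanyl)-4,8-dimethyldeca-4,8-dien-1-imine | CC(C)C[Al](CC(C)C)N=CCC/C(C)=C/CC/C(C)=C/CO[Si](C)(C)C(C)(C)C | intermediate
9 | (4E,8E)-10-{[tert-butyl(dimethyl)silyl]oxy}-4,8-dimethyldeca-4,8-dienal | O=CCC/C(C)=C/CC/C(C)=C/CO[Si](C)(C)C(C)(C)C | intermediate
10 | methyl acrylate | C=CC(=O)OC | starting material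
11 | methyl (6E,10E)-12-{[tert-butyl(dimethyl)silyl]oxy}-3-hydroxy-6,10-dimethyl-2-methylidenedodeca-6,10-dienoate (racemic) | C=C(C(=O)OC)C(O)CC/C(C)=C/CC/C(C)=C/CO[Si](C)(C)C(C)(C)C | intermediate
12 | methyl (6E,10E)-3-acetoxy-12-{[tert-butyl(dimethyl)silyl]oxy}-6,10-dimethyl-2-methylidenedodeca-6,10-dienoate (racemic) | C=C(C(=O)OC)C(OC(C)=O)CC/C(C)=C/CC/C(C)=C/CO[Si](C)(C)C(C)(C)C | intermediate
13 | 2-methylbut-3-yn-2-ol | CC(C)(O)C#C | starting material
14 | (3E)-2-methyl-4-(4,4,5,5-tetramethyl-1,3,2-dioxaborolan-2-yl)but-3-en-2-ol | CC(C)(O)/C=C/B1OC(C)(C)C(C)(C)O1 | intermediate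
15 | methyl (2E,6E,10E)-12-{[tert-butyl(dimethyl)silyl]oxy}-2-[(2E)-4-hydroxy-4-methylpent-2-en-1-yl]-6,10-dimethyldodeca-2,6,10-trienoate | CC(C)(O)/C=C/C/C(=C\CC/C(C)=C/CC/C(C)=C/CO[Si](C)(C)C(C)(C)C)C(=O)OC | intermediate
16 | lithium alkoxide of 15 | [Li+].CC(C)([O-])/C=C/C/C(=C\CC/C(C)=C/CC/C(C)=C/CO[Si](C)(C)C(C)(C)C)C(=O)OC | intermediate
17 | methyl (2E,6E,10E)-2-{(2E)-4-[(tert-butoxycarbonyl)oxy]-4-methylpent-2-en-1-yl}-12-{[tert-butyl(dimethyl)silyl]oxy}-6,10-dimethyldodeca-2,6,10-trienoate | CC(C)(C)OC(=O)OC(C)(C)/C=C/C/C(=C\CC/C(C)=C/CC/C(C)=C/CO[Si](C)(C)C(C)(C)C)C(=O)OC | intermediate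
18 | lithium carboxylate of 19 | [Li+].CC(C)(C)OC(=O)OC(C)(C)/C=C/C/C(=C\CC/C(C)=C/CC/C(C)=C/CO[Si](C)(C)C(C)(C)C)C([O-])=O | intermediate
19 | (2E,6E,10E)-2-{(2E)-4-[(tert-butoxycarbonyl)oxy]-4-methylpent-2-en-1-yl}-12-{[tert-butyl(dimethyl)silyl]oxy}-6,10-dimethyldodeca-2,6,10-trienoic acid (achiral) | CC(C)(C)OC(=O)OC(C)(C)/C=C/C/C(=C\CC/C(C)=C/CC/C(C)=C/CO[Si](C)(C)C(C)(C)C)C(=O)O | intermediate
20 | (3E,5S)-3-[(4E,8E)-10-{[tert-butyl(dimethyl)silyl]oxy}-4,8-dimethyldeca-4,8-dien-1-ylidene]-5-(2-methylprop-1-en-1-yl)oxolan-2-one | CC(C)=C[C@@H]1C/C(=C\CC/C(C)=C/CC/C(C)=C/CO[Si](C)(C)C(C)(C)C)C(=O)O1 | intermediate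
21 | (3E,5S)-3-[(4E,8E)-10-hydroxy-4,8-dimethyldeca-4,8-dien-1-ylidene]-5-(2-methylprop-1-en-1-yl)oxolan-2-one | CC(C)=C[C@@H]1C/C(=C\CC/C(C)=C/CC/C(C)=C/CO)C(=O)O1 | intermediate
22 | (2E,6E,10E)-3,7-dimethyl-10-[(5S)-5-(2-methylprop-1-en-1-yl)-2-oxooxolan-3-ylidene]deca-2,6-dienal | CC(C)=C[C@@H]1C/C(=C\CC/C(C)=C/CC/C(C)=C/C=O)C(=O)O1 | intermediate
23 | 1,3-dihydroxyacetone (supplied as its dimer) | OCC(=O)CO | starting material
24 | ethyl (triphenylphosphoranylidene)acetate | CCOC(=O)C=P(c1ccccc1)(c1ccccc1)c1ccccc1 | starting material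
25 | ethyl 4-hydroxy-3-(hydroxymethyl)but-2-enoate | CCOC(=O)C=C(CO)CO | intermediate
26 | 4-(hydroxymethyl)furan-2(5H)-one | O=C1C=C(CO)CO1 | intermediate
27 | 4-(bromomethyl)furan-2(5H)-one | O=C1C=C(CBr)CO1 | intermediate
28 | diethyl [(5-oxo-2,5-dihydrofuran-3-yl)methyl]phosphonate | CCOP(=O)(CC1=CC(=O)OC1)OCC | intermediate
29 | lithiated 28 (carbanion at the phosphorus-bearing carbon) | [Li+].CCOP(=O)([CH-]C1=CC(=O)OC1)OCC | intermediate
30 | (3E,5S)-3-[(4E,8E,10E)-4,8-dimethyl-11-(5-oxo-2,5-dihydrofuran-3-yl)undeca-4,8,10-trien-1-ylidene]-5-(2-methylprop-1-en-1-yl)oxolan-2-one | CC(C)=C[C@@H]1C/C(=C\CC/C(C)=C/CC/C(C)=C/C=C/C2=CC(=O)OC2)C(=O)O1 | target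

**Count**

Total steps: 18. Longest linear sequence: 14 steps (steps 1–7, 9–14 and 18, from geraniol); steps 8 and 15–17 prepare the two side fragments.

**Steps most likely to fail**

Step 12. The ligand may discriminate poorly between the two equilibrating allyl complexes, the allyl complex may lose a β-hydrogen from a C7 methyl group to give a diene, or the product may re-ionise and lose enantiopurity. The fallback sets out from 15 and replaces the palladium closure by reagent-controlled reduction. Oxidative 1,3-transposition of the tertiary allylic alcohol with pyridinium chlorochromate, (C5H5NH)[CrO3Cl], in CH2Cl2 (Babler–Dauben) should give the enone methyl (2E,6E,10E)-12-{[tert-butyl(dimethyl)silyl]oxy}-6,10-dimethyl-2-(4-methyl-2-oxopent-3-en-1-yl)dodeca-2,6,10-trienoate F1. Corey–Bakshi–Shibata reduction with (R)-2-methyl-CBS-oxazaborolidine and catecholborane in toluene at −78 °C, the alkenyl branch acting as the large group, should give methyl (2E,6E,10E)-12-{[tert-butyl(dimethyl)silyl]oxy}-2-[(2S)-2-hydroxy-4-methylpent-3-en-1-yl]-6,10-dimethyldodeca-2,6,10-trienoate F2. Catalytic pyridinium p-toluenesulfonate in toluene then closes ring A with loss of methanol, and the route is rejoined at 20; compounds 16–19 are bypassed.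

Step 9. Transmetallation from boron may be slow enough for the allyl complex to lose a β-hydrogen, the boronate may protodeboronate, or the E/Z control at C3=C8 may be incomplete. The fallback sets out from 11 (so that acetate 12 is not needed) and from 14. Aqueous KHF2 in MeOH converts 14 into potassium trifluoro[(1E)-3-hydroxy-3-methylbut-1-en-1-yl]borate F3. With [RhCl(cod)]2 as catalyst in MeOH/toluene at rt to 50 °C, the alkenylrhodium adds 1,4 to the acrylate unit of 11 and β-hydroxy elimination follows, a sequence known to favour E trisubstituted enoates. The route is rejoined at 15.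

Step 18. The phosphonate may be deprotonated at the ring methylene of the butenolide instead of at the phosphorus-bearing carbon, base may move the ring A alkylidene into the ring, or the new alkene may form as an E/Z mixture. The fallback sets out from 22. Takai olefination (CrCl2, CHI3, THF, 0 °C) should give (3E,5S)-3-[(4E,8E,10E)-11-iodo-4,8-dimethylundeca-4,8,10-trien-1-ylidene]-5-(2-methylprop-1-en-1-yl)oxolan-2-one F4. A palladium-free Stille-type coupling with commercial 4-(tributylstannyl)furan-2(5H)-one, mediated by copper thiophene-2-carboxylate (CuO2CC4H3S, monovalent copper) in N-methylpyrrolidone at 0 °C, then joins the butenolide without a catalyst that could re-ionise ring A. The route is rejoined at 30.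

**Further compounds**

F1 | step 12 | methyl (2E,6E,10E)-12-{[tert-butyl(dimethyl)silyl]oxy}-6,10-dimethyl-2-(4-methyl-2-oxopent-3-en-1-yl)dodeca-2,6,10-trienoate | CC(C)=CC(=O)C/C(=C\CC/C(C)=C/CC/C(C)=C/CO[Si](C)(C)C(C)(C)C)C(=O)OC
F2 | step 12 | methyl (2E,6E,10E)-12-{[tert-butyl(dimethyl)silyl]oxy}-2-[(2S)-2-hydroxy-4-methylpent-3-en-1-yl]-6,10-dimethyldodeca-2,6,10-trienoate | CC(C)=C[C@@H](O)C/C(=C\CC/C(C)=C/CC/C(C)=C/CO[Si](C)(C)C(C)(C)C)C(=O)OC
F3 | step 9 | potassium trifluoro[(1E)-3-hydroxy-3-methylbut-1-en-1-yl]borate | [K+].CC(C)(O)/C=C/[B-](F)(F)F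
F4 | step 18 | (3E,5S)-3-[(4E,8E,10E)-11-iodo-4,8-dimethylundeca-4,8,10-trien-1-ylidene]-5-(2-methylprop-1-en-1-yl)oxolan-2-one | CC(C)=C[C@@H]1C/C(=C\CC/C(C)=C/CC/C(C)=C/C=C/I)C(=O)O1
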